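**Retrosynthetic overview**
1. The strategy rests on the spiro carbon C14' (abietane numbering, primes for the 20-nor upper half). It is the ether carbon of C14–O–C14', benzylic to ring B', allylic to C12'=C13' of ring C', and 1,5 to C7 of ring B. The dihydrofuran ring O–C14–C8–C7–C14' is therefore closed last by making C7–C14'.
2. Target ⇒ (catechol oxidation with ortho-quinone to quinone-methide shift; acid deprotection) protected spirocycle ⇒ (carbene 1,5 C–H insertion with retention) C7 diazo compound. This compound carries the upper half as a secondary C14' ether, and a C11' ketal keeps ring C' non-aromatic.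
3. Diazo ether ⇒ (MnO2; hydrazine) C7 ketone ⇒ (Mitsunobu, inversion at C14') lower 14-hydroxy-7-ketone + upper (14'S)-carbinol.
4. Lower half: carnosic acid supplies rings A, B, C and C5/C10; C20 CO2H is cut down to CH3, C14 is brominated then hydroxylated, and C7 is oxidised. Upper half: ring B' is bought, ring A' is closed by reductive Heck reaction, and ring C' is built by Moore rearrangement of a squarate adduct and then dearomatised to the quinone monoketal.
5. Order of ring formation: A', then C', then the dihydrofuran.

Key step: step 23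

Assumption: the sense of induction in step 19 is assigned with the isopropyl-bearing C13' flank as the larger group of the C14' ketone; should the carbinol prove to be (14'R), the enantiomeric oxazaborolidine is used and nothing else changes.

**Step 1**
Reactants: 1 (+)-carnosic acid (11,12-dihydroxyabieta-8,11,13-trien-20-oic acid; 5α-H, 10β-CO2H)
Product: 2 methoxymethyl 11,12-bis(methoxymethoxy)abieta-8,11,13-trien-20-oate
Conditions: NaH, MOMCl, THF–DMF, 0 °C → rt, Ar
Reagents that add atoms: chloromethyl methyl ether (MOMCl), COCCl
Why: Williamson-type O-alkylation of the carboxylate and both phenoxides masks the three acidic groups in one operation, base-stable acetals being chosen because they must outlast hot alkali, palladium catalysis and hydrazine and still leave under mild acid at the end.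

**Step 2**
Reactants: 2 tris-MOM carnosate
Product: 3 11,12-bis(methoxymethoxy)abieta-8,11,13-trien-20-ol
Conditions: LiAlH4, THF, reflux
Reagents that add atoms: none
Why: Ester reduction with LiAlH4 succeeds because the acyloxymethyl ether is an activated ester, so hydride reaches even this neopentyl carbonyl and gives the C20 carbinol without change at C10 or at the aryl acetals.

**Step 3**
Reactants: 3 C20 carbinol
Product: 4 11,12-bis(methoxymethoxy)abieta-8,11,13-trien-20-al
Conditions: (n-Pr4N)RuO4 (5 mol %), NMO, 4 Å MS, CH2Cl2, rt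
Reagents that add atoms: none
Why: Ley–Griffith oxidation works under neutral conditions, stops at the non-enolisable aldehyde and leaves the acetals alone.

**Step 4**
Reactants: 4 C20 aldehyde
Product: 6 11,12-bis(methoxymethoxy)abieta-8,11,13-triene (10β-methyl), via C20 hydrazone 5 (not isolated)
Conditions: N2H4·H2O, KOH, diethylene glycol, 130 °C then 200 °C
Reagents that add atoms: none
Why: Wolff–Kishner reduction in the Huang-Minlon form takes the non-enolisable aldehyde to the C10 methyl group that the target carries in place of the carboxyl group of carnosic acid, and it avoids C20 sulfonate or cation chemistry that would trigger aryl migration and ring expansion.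

**Step 5**
Reactants: 6 bis-MOM abietatriene
Product: 7 14-bromo-11,12-bis(methoxymethoxy)abieta-8,11,13-triene
Conditions: NBS, MeCN, 0 °C → rt, dark
Reagents that add atoms: N-bromosuccinimide, O=C1CCC(=O)N1Br
Why: Electrophilic aromatic bromination has only one open ring position, C14, which is para to the C11 oxygen, and the polar medium in the dark keeps radical benzylic bromination out.

**Step 6**
Reactants: 7 14-bromide
Product: 8 14-bromo-11,12-bis(methoxymethoxy)abieta-8,11,13-trien-7-one
Conditions: CrO3 (5 mol %), t-BuOOH (70 % aq), CH2Cl2, rt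
Reagents that add atoms: tert-butyl hydroperoxide, CC(C)(C)OO
Why: CrO3-catalysed benzylic oxidation attacks C7, the only benzylic methylene, because its pseudo-axial C–H bond overlaps with the arene para to the C12 oxygen whereas the isopropyl methine is locked in the ring plane between two ortho substituents.

**Step 7**
Reactants: 8 14-bromo-7-ketone
Product: 9 14-hydroxy-11,12-bis(methoxymethoxy)abieta-8,11,13-trien-7-one
Conditions: Pd2(dba)3 (2 mol %), t-BuXPhos (8 mol %), KOH, 1,4-dioxane–H2O, 100 °C; aq NH4Cl
Reagents that add atoms: potassium hydroxide, [K+].[OH-]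
Why: Palladium-catalysed hydroxylation of the aryl bromide (C–O cross-coupling with hydroxide) is favoured by the ortho ketone and a bulky biarylphosphine, leaves the base-stable acetals intact and cannot epimerise C5, which is not alpha to the ketone.

**Step 8**
Reactants: 10 2-bromo-3-hydroxybenzaldehyde
Product: 11 2-bromo-3-(methoxymethoxy)benzaldehyde
Conditions: NaH, MOMCl, THF, 0 °C → rt
Reagents that add atoms: chloromethyl methyl ether (MOMCl), COCCl
Why: Williamson-type O-alkylation protects the future C6' phenol as the same acid-labile acetal that is used in the lower half.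

**Step 9**
Reactants: 11 MOM-protected bromoaldehyde; 12 4-bromo-2-methylbut-1-ene
Product: 14 rac-1-[2-bromo-3-(methoxymethoxy)phenyl]-4-methylpent-4-en-1-ol, via homoallyl Grignard reagent 13 (not isolated)
Conditions: 12, Mg, THF; then 11, 0 °C; aq NH4Cl
Reagents that add atoms: none
Why: Grignard addition to the aldehyde joins C1' to C2', and the racemic carbinol centre does not matter because it is flattened in step 10.

**Step 10**
Reactants: 14 racemic benzylic alcohol
Product: 15 1-[2-bromo-3-(methoxymethoxy)phenyl]-4-methylpent-4-en-1-one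
Conditions: (n-Pr4N)RuO4 (5 mol %), NMO, 4 Å MS, CH2Cl2, rt
Reagents that add atoms: none
Why: Ley–Griffith oxidation of the benzylic alcohol gives the aryl ketone without touching the 1,1-disubstituted alkene or the acetal.

**Step 11**
Reactants: 15 bromoaryl enone precursor
Product: 16 5-(methoxymethoxy)-4,4-dimethyl-3,4-dihydronaphthalen-1(2H)-one (rings A' and B')
Conditions: Pd(OAc)2 (5 mol %), PPh3, HCO2Na, Et4NCl, DMF, 90 °C
Reagents that add atoms: none
Why: Reductive Heck cyclisation closes ring A' and sets the C4' gem-dimethyl carbon by oxidative addition of zerovalent palladium into the C5'–Br bond, 6-exo-trig carbopalladation at the disubstituted alkene carbon and formate reduction of the neopentyl palladium alkyl, which has no beta hydrogen.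

**Step 12**
Reactants: 16 tetralone
Product: 17 8-bromo-5-(methoxymethoxy)-4,4-dimethyl-3,4-dihydronaphthalen-1(2H)-one
Conditions: NBS, MeCN, 0 °C → rt
Reagents that add atoms: N-bromosuccinimide, O=C1CCC(=O)N1Br
Why: Electrophilic bromination with NBS in acetonitrile goes para to the acetal oxygen (C9'), the ortho carbon C7' being screened by the acetal chain that the C4' methyl groups push toward it.

**Step 13**
Reactants: 17 bromotetralone
Product: 18 (1S)-8-bromo-5-(methoxymethoxy)-4,4-dimethyl-1,2,3,4-tetrahydronaphthalen-1-ol
Conditions: (R)-2-methyl-CBS-oxazaborolidine (10 mol %), BH3·SMe2, THF, −20 °C; MeOH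
Reagents that add atoms: none
Why: Corey–Bakshi–Shibata reduction sets C1' by reagent control, the aryl flank acting as the large group and the C2' methylene as the small one so that the (R)-catalyst gives the (S)-carbinol.

**Step 14**
Reactants: 18 (S)-tetralol
Product: 19 tert-butyldimethylsilyl ether of 18
Conditions: TBSCl, imidazole, DMAP (cat), DMF, 40 °C
Reagents that add atoms: tert-butyldimethylsilyl chloride, CC(C)(C)[Si](C)(C)Cl
Why: Silyl ether formation blocks the C1' hydroxyl against organolithium, Mitsunobu and carbene chemistry, and the chloride rather than the triflate is used because silyl triflates attack aryl MOM ethers.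

**Step 15**
Reactants: 20 di-tert-butyl squarate
Product: 22 3-tert-butoxy-4-isopropylcyclobut-3-ene-1,2-dione, via chloromagnesium alkoxide 21 (not isolated)
Conditions: i-PrMgCl, THF, −78 °C; (CF3CO)2O, −78 °C → rt; aq NaHCO3
Reagents that add atoms: isopropylmagnesium chloride, CC(C)[Mg]Cl
Why: 1,2-Addition of the Grignard reagent to one of the two equivalent carbonyls and trifluoroacetylation of the alkoxide, whose ionisation is pushed by the vinylogous tert-butoxy group that then leaves, is the standard transposition of a squarate ester into a 3-alkoxy-4-alkylcyclobutenedione, and the tert-butyl ester is chosen so that the later C12' oxygen can be freed by mild acid.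

**Step 16**
Reactants: 19 aryl bromide; 22 isopropylcyclobutenedione
Product: 25 4-aryl-3-tert-butoxy-4-methoxy-2-isopropylcyclobut-2-en-1-one (aryl = C9' of 19; epimers at the ring carbinol carbon), via aryllithium 23 (not isolated), via lithium alkoxide 24 (not isolated)
Conditions: n-BuLi, Et2O–THF, −78 °C, 15 min; 22, −78 °C; MeOTf, −78 → 0 °C
Reagents that add atoms: methyl trifluoromethanesulfonate, COS(=O)(=O)C(F)(F)F
Why: Bromine–lithium exchange, 1,2-addition to the more electrophilic carbonyl of 22 (the one next to C–OtBu, the other being a vinylogous ester) and O-methylation of the alkoxide build C9'–C11' and mark the C11' oxygen as a methyl ether, the new carbinol carbon being an epimer mixture that is flattened in step 17 and the short cold lithiation keeping the 1,4 oxygen-to-carbon silyl shift out.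

**Step 17**
Reactants: 25 arylcyclobutenone
Product: 27 upper-half naphthol (14'-OH; 13'-isopropyl; 12'-OtBu; 11'-OMe; 6'-OMOM; (1'S)-OTBS), via vinylketene 26 (not isolated)
Conditions: PhMe, 110 °C, Ar
Reagents that add atoms: none
Why: Moore rearrangement forms ring C', since thermal conrotatory 4π opening turns the methoxy group outward and the aryl group inward, the vinylketene closes by 6π electrocyclisation onto C8' (the only free ortho carbon) and tautomerisation leaves the C14' oxygen as the only free phenol, para to the C11' methyl ether.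

**Step 18**
Reactants: 27 naphthol
Product: 28 upper-half quinone monoketal (C14' ketone; C11' dimethyl ketal; C12'=C13' tert-butyl enol ether)
Conditions: PhI(OAc)2, dry MeOH, 0 °C; NaHCO3 quench
Reagents that add atoms: methanol, CO
Why: Oxidative dearomatisation of a 4-methoxy-1-naphthol with PhI(OAc)2 in methanol traps the phenoxenium ion at the methoxy-bearing para carbon C11', which fixes C11' as sp3 and leaves C14' as the only ketone.

**Step 19**
Reactants: 28 quinone monoketal
Product: 29 (1'S,14'S)-carbinol of the upper half
Conditions: (R)-2-methyl-CBS-oxazaborolidine (30 mol %), BH3·SMe2, THF–PhMe, −20 → 0 °C; MeOH, Et3N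
Reagents that add atoms: none
Why: Corey–Bakshi–Shibata reduction delivers hydride 1,2 to the C14' ketone with the boron bound to the carbonyl lone pair on the peri-H (aryl) side, so that the isopropyl-bearing C13' flank is the large group and the (R)-catalyst sets (14'S); because C1' is already fixed the minor epimer is a diastereomer that is removed on triethylamine-deactivated silica.

**Step 20**
Reactants: 9 lower 14-hydroxy-7-ketone; 29 upper (14'S)-carbinol
Product: 30 (14'R)-ether ketone (O14 of 9 bound to C14' of the upper half)
Conditions: PPh3, DIAD, PhMe (concentrated), 0 °C → rt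
Reagents that add atoms: none
Why: In this Mitsunobu etherification the phenoxide of 9 displaces the oxyphosphonium group at the benzylic and allylic secondary carbon by SN2 with inversion from (14'S) to (14'R), in analogy to Mitsunobu aryl glycosylation of lactols, an apolar cold medium holding back ionisation while attack at C12' is blocked by the neighbouring ketal and tert-butoxy group.

**Step 21**
Reactants: 30 ether ketone
Product: 31 C7 hydrazone of 30
Conditions: N2H4·H2O (20 equiv), EtOH, 70 °C, sealed, no acid
Reagents that add atoms: hydrazine (as hydrate), NN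
Why: Hydrazone condensation is run under basic, acid-free conditions, where attack on the C7 carbonyl comes perpendicular to the ring so that the in-plane peri ether slows it only moderately, excess hydrazine suppresses azine formation, and ketal, enol ether, acetals and silyl ether are all stable.

**Step 22**
Reactants: 31 hydrazone
Product: 32 C7 diazo compound (7-diazo lower half bearing the upper half as the (14'R) secondary ether)
Conditions: activated MnO2 (10 equiv), CH2Cl2, 0 °C; filtration through Celite under Ar, solution used at once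
Reagents that add atoms: none
Why: Dehydrogenation of a free hydrazone with MnO2 is the neutral standard entry to aryl alkyl diazo compounds, and the solution is only filtered and carried on because the electron-rich diazoalkane is protonated by traces of acid.

**Step 23**
Reactants: 32 C7 diazo compound
Product: 34 spiro dihydrobenzofuran (7S,14'R; C11' ketal and C12' tert-butyl enol ether retained), via C7 rhodium carbene 33 (not isolated)
Conditions: Rh2(O2CCPh3)4 (1 mol %), 4 Å MS, CH2Cl2, −20 → 0 °C, slow addition of 32
Reagents that add atoms: none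
Why: The nucleophilic diazo carbon C7 binds an axial site of the divalent-rhodium dimer and loses N2 to give the aryl/alkyl (donor/donor) carbene 33, whose vacant p orbital takes up the C14'–H bond through a five-membered, hydride-transfer-like transition state in which C7–H and C7–C14' are made on the face of C14' that the hydrogen leaves. The closest known reaction type is the intramolecular 1,5 C–H insertion of dirhodium donor/donor carbenes, made from ortho-alkoxyaryl ketone hydrazones with MnO2, into ether alpha C–H bonds to give 2,3-dihydrobenzofurans, here applied to a methine carbon so that a quaternary centre results. The single ring closed is the dihydrofuran O–C14–C8–C7–C14', formed by 1,5-insertion (five-membered closure), fused to rings B and C and spiro to ring C'. C14' is controlled by the substrate: the configuration installed in steps 19 and 20 is retained, since even a fully developed oxocarbenium/alkylrhodium ion pair is held by the O14 tether and should collapse faster than the partial O14=C14' double bond can rotate, while C7 should take its hydrogen on the alpha face (C14' pseudo-equatorial, away from the axial C20 methyl) and is erased in step 26, so that either C7 epimer serves. The step needs 1,5-insertion to outrun the 1,2-hydride shift from C6, azine formation and attack on the C12'=C13' enol ether, and the substrate secures this because the C14'–H bond is activated three times over (alpha to oxygen, benzylic, allylic) and because the ortho groups at C13 and C8 twist the O14–C14' bond out of the arene plane and hold that hydrogen over the carbene carbon, helped by bulky triphenylacetate ligands, low temperature and slow addition. Acid is kept out with sieves and base-washed glassware because only the C11' ketal stops ring C' from losing methanol and aromatising.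

**Step 24**
Reactants: 34 spiro ketal
Product: 35 spiro C11' ketone (alpha-tert-butoxy enone in ring C')
Conditions: PPTS (10 mol %), acetone–H2O (10:1), 0 °C
Reagents that add atoms: water, O
Why: Mild acid-catalysed ketal hydrolysis, driven by a benzylic oxocarbenium ion and relief of bay-region crowding against C1', frees the C11' ketone first, and this acceptor then deactivates the C14'–O bond toward ionisation before stronger acid is applied.

**Step 25**
Reactants: 35 spiro C11' ketone
Product: 36 fully deprotected spiro catechol (11,12,6',12',1'-pentahydroxy; 7-H)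
Conditions: 3 M aq HCl–THF (1:3), 40 °C, degassed, Ar
Reagents that add atoms: none
Why: Brønsted-acid cleavage removes the three aryl MOM acetals, the silyl ether and the tert-butyl enol ether (which leaves as the tert-butyl cation and so needs no protonation of the electron-poor C12'=C13' bond, as a methyl ether would), while C1' and C14' hold because either carbocation would be attached to ring B' next to its C11' acyl substituent.

**Step 26**
Reactants: 36 spiro catechol
Product: 38 CNP0266922.1 (5S,10S,14'R,1'S), via 11,12-ortho-quinone 37 (not isolated)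
Conditions: Ag2O, Et2O–CH2Cl2, rt, dark; filtration, then stirring over silica gel
Reagents that add atoms: none
Why: Ag2O oxidises the most electron-rich unit, the 11,12-catechol, to the ortho-quinone, whose C7–H is vinylogously alpha to the C11 carbonyl so that a prototropic shift gives the extended 11-hydroxy-12-oxo quinone methide and erases the C7 stereocentre.

**Compound list**
1 | (+)-carnosic acid | CC(C)c1cc2c(c(O)c1O)[C@@]1(C(=O)O)CCCC(C)(C)[C@@H]1CC2 | starting material
2 | methoxymethyl 11,12-bis(methoxymethoxy)abieta-8,11,13-trien-20-oate | CC(C)c1cc2c(c(OCOC)c1OCOC)[C@@]1(C(=O)OCOC)CCCC(C)(C)[C@@H]1CC2 | intermediate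
3 | 11,12-bis(methoxymethoxy)abieta-8,11,13-trien-20-ol | CC(C)c1cc2c(c(OCOC)c1OCOC)[C@@]1(CO)CCCC(C)(C)[C@@H]1CC2 | intermediate
4 | 11,12-bis(methoxymethoxy)abieta-8,11,13-trien-20-al | CC(C)c1cc2c(c(OCOC)c1OCOC)[C@@]1(C=O)CCCC(C)(C)[C@@H]1CC2 | intermediate
5 | C20 hydrazone of 4 (not isolated) | CC(C)c1cc2c(c(OCOC)c1OCOC)[C@@]1(C=NN)CCCC(C)(C)[C@@H]1CC2 | intermediate
6 | (5S,10S)-11,12-bis(methoxymethoxy)abieta-8,11,13-triene | CC(C)c1cc2c(c(OCOC)c1OCOC)[C@@]1(C)CCCC(C)(C)[C@@H]1CC2 | intermediate
7 | 14-bromo-11,12-bis(methoxymethoxy)abieta-8,11,13-triene | CC(C)c1c(Br)c2c(c(OCOC)c1OCOC)[C@@]1(C)CCCC(C)(C)[C@@H]1CC2 | intermediate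
8 | 14-bromo-11,12-bis(methoxymethoxy)abieta-8,11,13-trien-7-one | CC(C)c1c(Br)c2c(c(OCOC)c1OCOC)[C@@]1(C)CCCC(C)(C)[C@@H]1CC2=O | intermediate
9 | 14-hydroxy-11,12-bis(methoxymethoxy)abieta-8,11,13-trien-7-one | CC(C)c1c(O)c2c(c(OCOC)c1OCOC)[C@@]1(C)CCCC(C)(C)[C@@H]1CC2=O | intermediate
10 | 2-bromo-3-hydroxybenzaldehyde | O=Cc1cccc(O)c1Br | starting material
11 | 2-bromo-3-(methoxymethoxy)benzaldehyde | O=Cc1cccc(OCOC)c1Br | intermediate
12 | 4-bromo-2-methylbut-1-ene | C=C(C)CCBr | starting material
13 | (3-methylbut-3-en-1-yl)magnesium bromide (not isolated) | C=C(C)CC[Mg]Br | intermediate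
14 | rac-1-[2-bromo-3-(methoxymethoxy)phenyl]-4-methylpent-4-en-1-ol | C=C(C)CCC(O)c1cccc(OCOC)c1Br | intermediate
15 | 1-[2-bromo-3-(methoxymethoxy)phenyl]-4-methylpent-4-en-1-one | C=C(C)CCC(=O)c1cccc(OCOC)c1Br | intermediate
16 | 5-(methoxymethoxy)-4,4-dimethyl-3,4-dihydronaphthalen-1(2H)-one | O=C1CCC(C)(C)c2c1cccc2OCOC | intermediate
17 | 8-bromo-5-(methoxymethoxy)-4,4-dimethyl-3,4-dihydronaphthalen-1(2H)-one | O=C1CCC(C)(C)c2c1c(Br)ccc2OCOC | intermediate
18 | (1S)-8-bromo-5-(methoxymethoxy)-4,4-dimethyl-1,2,3,4-tetrahydronaphthalen-1-ol | Brc1ccc(OCOC)c2c1[C@@H](O)CCC2(C)C | intermediate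
19 | (1S)-TBS ether of 18 | Brc1ccc(OCOC)c2c1[C@@H](O[Si](C)(C)C(C)(C)C)CCC2(C)C | intermediate
20 | di-tert-butyl squarate (3,4-di-tert-butoxycyclobut-3-ene-1,2-dione) | CC(C)(C)OC1=C(OC(C)(C)C)C(=O)C1=O | starting material
21 | chloromagnesium alkoxide of 2,3-di-tert-butoxy-4-hydroxy-4-isopropylcyclobut-2-enone, racemic (not isolated) | CC(C)C1(O[Mg]Cl)C(=O)C(OC(C)(C)C)=C1OC(C)(C)C | intermediate
22 | 3-tert-butoxy-4-isopropylcyclobut-3-ene-1,2-dione | CC(C)C1=C(OC(C)(C)C)C(=O)C1=O | intermediate
23 | C9' aryllithium from 19 (not isolated) | [Li]c1ccc(OCOC)c2c1[C@@H](O[Si](C)(C)C(C)(C)C)CCC2(C)C | intermediate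
24 | lithium alkoxide adduct of 23 and 22, epimers at the ring carbinol carbon (not isolated) | CC(C)C1=C(OC(C)(C)C)C(O[Li])(c2ccc(OCOC)c3c2[C@@H](O[Si](C)(C)C(C)(C)C)CCC3(C)C)C1=O | intermediate
25 | 4-aryl-3-tert-butoxy-4-methoxy-2-isopropylcyclobut-2-en-1-one, epimers at C4 of the four-membered ring, (1'S) | CC(C)C1=C(OC(C)(C)C)C(OC)(c2ccc(OCOC)c3c2[C@@H](O[Si](C)(C)C(C)(C)C)CCC3(C)C)C1=O | intermediate
26 | vinylketene with aryl cis to the ketene arm (not isolated) | O=C=C(C(C)C)/C(OC(C)(C)C)=C(/OC)c1ccc(OCOC)c2c1[C@@H](O[Si](C)(C)C(C)(C)C)CCC2(C)C | intermediate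
27 | (1'S)-12'-tert-butoxy-11'-methoxy-6'-(methoxymethoxy)-1'-(TBSO)-20-norabieta-5(10),6,8,11,13-pentaen-14'-ol | CC(C)c1c(O)c2cc(OCOC)c3c(c2c(OC)c1OC(C)(C)C)[C@@H](O[Si](C)(C)C(C)(C)C)CCC3(C)C | intermediate
28 | (1'S)-12'-tert-butoxy-11',11'-dimethoxy-6'-(methoxymethoxy)-1'-(TBSO)-20-norabieta-5(10),6,8,12-tetraen-14'-one | CC(C)C1=C(OC(C)(C)C)C(OC)(OC)c2c(cc(OCOC)c3c2[C@@H](O[Si](C)(C)C(C)(C)C)CCC3(C)C)C1=O | intermediate
29 | (1'S,14'S)-carbinol from 28 | O[C@@H]1C(C(C)C)=C(OC(C)(C)C)C(OC)(OC)c2c1cc(OCOC)c1c2[C@@H](O[Si](C)(C)C(C)(C)C)CCC1(C)C | intermediate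
30 | (14'R)-ether ketone, O14 of 9 bound to C14' of the upper half | CC(C)c1c(O[C@H]2C(C(C)C)=C(OC(C)(C)C)C(OC)(OC)c3c2cc(OCOC)c2c3[C@@H](O[Si](C)(C)C(C)(C)C)CCC2(C)C)c2c(c(OCOC)c1OCOC)[C@@]1(C)CCCC(C)(C)[C@@H]1CC2=O | intermediate
31 | C7 hydrazone of 30 | CC(C)c1c(O[C@H]2C(C(C)C)=C(OC(C)(C)C)C(OC)(OC)c3c2cc(OCOC)c2c3[C@@H](O[Si](C)(C)C(C)(C)C)CCC2(C)C)c2c(c(OCOC)c1OCOC)[C@@]1(C)CCCC(C)(C)[C@@H]1CC2=NN | intermediate
32 | C7 diazo compound (key-step precursor) | CC(C)c1c(O[C@H]2C(C(C)C)=C(OC(C)(C)C)C(OC)(OC)c3c2cc(OCOC)c2c3[C@@H](O[Si](C)(C)C(C)(C)C)CCC2(C)C)c2c(c(OCOC)c1OCOC)[C@@]1(C)CCCC(C)(C)[C@@H]1CC2=[N+]=[N-] | intermediate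
33 | C7 rhodium carbene, the Rh2(O2CCPh3)4 unit drawn as its carbene-bearing Rh atom (not isolated) | CC(C)c1c(O[C@H]2C(C(C)C)=C(OC(C)(C)C)C(OC)(OC)c3c2cc(OCOC)c2c3[C@@H](O[Si](C)(C)C(C)(C)C)CCC2(C)C)c2c(c(OCOC)c1OCOC)[C@@]1(C)CCCC(C)(C)[C@@H]1CC2=[Rh] | intermediate
34 | (7S,14'R)-spiro dihydrobenzofuran with C11' ketal and C12' tert-butyl enol ether (key-step product) | CC(C)c1c2O[C@@]3([C@@H]4c2c(c(OCOC)c1OCOC)[C@@]1(C)CCCC(C)(C)[C@@H]1C4)C(C(C)C)=C(OC(C)(C)C)C(OC)(OC)c1c3cc(OCOC)c2c1[C@@H](O[Si](C)(C)C(C)(C)C)CCC2(C)C | intermediate
35 | spiro C11' ketone | CC(C)c1c2O[C@@]3([C@@H]4c2c(c(OCOC)c1OCOC)[C@@]1(C)CCCC(C)(C)[C@@H]1C4)C(C(C)C)=C(OC(C)(C)C)C(=O)c1c3cc(OCOC)c2c1[C@@H](O[Si](C)(C)C(C)(C)C)CCC2(C)C | intermediate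
36 | deprotected spiro catechol | CC(C)c1c2O[C@@]3([C@@H]4c2c(c(O)c1O)[C@@]1(C)CCCC(C)(C)[C@@H]1C4)C(C(C)C)=C(O)C(=O)c1c3cc(O)c2c1[C@@H](O)CCC2(C)C | intermediate
37 | 11,12-ortho-quinone (not isolated) | CC(C)C1=C2O[C@@]3([C@@H]4C2=C(C(=O)C1=O)[C@@]1(C)CCCC(C)(C)[C@@H]1C4)C(C(C)C)=C(O)C(=O)c1c3cc(O)c2c1[C@@H](O)CCC2(C)C | intermediate
38 | CNP0266922.1, (5S,10S,14'R,1'S) | CC(C)C1=C2O[C@@]3(C4=C2C(=C(O)C1=O)[C@@]1(C)CCCC(C)(C)[C@@H]1C4)C(C(C)C)=C(O)C(=O)c1c3cc(O)c2c1[C@@H](O)CCC2(C)C | target

**Step count and risk**

Total step count: 26. Longest linear sequence: 18 steps (steps 8–14 and 16–26, from 2-bromo-3-hydroxybenzaldehyde).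

The three steps most likely to fail:

1. **Step 23.**
   - Risk: migration of a C6 hydrogen to the carbene carbon may outrun insertion. Hydride transfer may also run to completion, so that the ion pair loses its stereochemical memory or fragments with loss of the tert-butyl group.
   - Fallback: the C7–C14' bond is made photochemically from ketone 30, without any diazo compound.
   - Irradiation of 30 (350 nm, degassed benzene, rt) should trigger a Norrish–Yang photocyclisation of the ortho-alkoxyaryl ketone. The excited C7 carbonyl oxygen abstracts the C14' hydrogen, and the 1,5-biradical closes to the spiro C7 carbinol F1. Its C14' epimers are diastereomers and are separated by chromatography.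
   - The conditions of step 24 convert F1 into the C11' ketone F2.
   - The conditions of step 25 then strip the remaining groups. The tertiary C7 carbinol, para to the freed 12-OH, ionises and loses water, so the quinone methide forms directly.
   - The fallback rejoins the route at 38, with no oxidation step.

2. **Step 20.**
   - Risk: the oxyphosphonium salt may ionise to a vinylogous oxocarbenium ion before the hindered, hydrogen-bonded phenoxide attacks. This would erode the C14' configuration, allow capture at C12', or cause loss of isobutene.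
   - Fallback: the other C–O bond (aryl C14–O) is formed, so that C14' is never a leaving-group carbon and its configuration is retained.
   - Ketone 28 is reduced with the (S)-oxazaborolidine and BH3·SMe2 to the (1'S,14'R)-carbinol F3.
   - F3 is joined to aryl bromide 8 by a copper-catalysed Ullmann-type C–O coupling (CuI, 3,4,7,8-tetramethyl-1,10-phenanthroline, Cs2CO3, PhMe, 100 °C), which the ortho ketone of 8 assists.
   - The fallback rejoins the route at 30.

3. **Step 21.**
   - Risk: condensation at the peri-flanked, electron-rich C7 ketone may be slow without acid. Prolonged heating may then cause solvolysis of the C14' ether or loss of methanol from ring C'.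
   - Fallback: the nitrogen is placed on C7 before the halves are joined.
   - Phenol ketone 9 is condensed with 1,2-bis(tert-butyldimethylsilyl)hydrazine (Sc(OTf)3, 1 mol %, CH2Cl2, rt) to the N-silyl hydrazone F4.
   - F4 is coupled with 29 under the conditions of step 20 to the coupled N-silyl hydrazone F5.
   - The N–Si bond, far more labile than the secondary C1' silyl ether, is cut with one equivalent of TBAF in THF at −20 °C.
   - The fallback rejoins the route at 31.

**Further compounds**
F1 | step 23 | spiro C7 carbinol from photocyclisation of 30 (C7 configuration of no consequence) | CC(C)c1c2O[C@@]3(C4(O)c2c(c(OCOC)c1OCOC)[C@@]1(C)CCCC(C)(C)[C@@H]1C4)C(C(C)C)=C(OC(C)(C)C)C(OC)(OC)c1c3cc(OCOC)c2c1[C@@H](O[Si](C)(C)C(C)(C)C)CCC2(C)C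
F2 | step 23 | C11' ketone of F1 | CC(C)c1c2O[C@@]3(C4(O)c2c(c(OCOC)c1OCOC)[C@@]1(C)CCCC(C)(C)[C@@H]1C4)C(C(C)C)=C(OC(C)(C)C)C(=O)c1c3cc(OCOC)c2c1[C@@H](O[Si](C)(C)C(C)(C)C)CCC2(C)C
F3 | step 20 | (1'S,14'R)-carbinol from 28 | O[C@H]1C(C(C)C)=C(OC(C)(C)C)C(OC)(OC)c2c1cc(OCOC)c1c2[C@@H](O[Si](C)(C)C(C)(C)C)CCC1(C)C
F4 | step 21 | N-(tert-butyldimethylsilyl)hydrazone of 9 | CC(C)c1c(O)c2c(c(OCOC)c1OCOC)[C@@]1(C)CCCC(C)(C)[C@@H]1CC2=NN[Si](C)(C)C(C)(C)C
F5 | step 21 | N-(tert-butyldimethylsilyl)hydrazone of 30 | CC(C)c1c(O[C@H]2C(C(C)C)=C(OC(C)(C)C)C(OC)(OC)c3c2cc(OCOC)c2c3[C@@H](O[Si](C)(C)C(C)(C)C)CCC2(C)C)c2c(c(OCOC)c1OCOC)[C@@]1(C)CCCC(C)(C)[C@@H]1CC2=NN[Si](C)(C)C(C)(C)C
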